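In a one-step world you would simply heat: each partner consumed gives one target, and hotter only gets you there sooner. Your decision here is the temperature of the next run, with charge and time fixed.

the same everywhere: catalyst 3.3 mol%

| charge | starting material | partner | temperature | remark | time |
|---|---|---|---|---|---|
| spring | 26 mM | 0.64 equiv | 70 °C | run made earlier |  |
| midnight | 26 mM | 1.4 equiv | 92 °C | run made earlier |  |
| winter | 52 mM | 0.95 equiv | 70 °C | run made earlier |  |
| grey | 26 mM | 0.950 equiv | 60 °C |  | 2.0 h |
| red | 26 mM | 0.950 equiv | 100 °C |  | 2.0 h |
| violet | 26 mM | 0.950 equiv | 80 °C |  | 2.0 h |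

| run | time / min | target / % |
|---|---|---|
| spring | 10.0 | 34.7 |
| spring | 20.0 | 46.6 |
| spring | 30.0 | 52.6 |
| spring | 40.0 | 54.2 |
| spring | 50.0 | 55.2 |
| spring | 60.0 | 56.0 |
| midnight | 3.00 | 55.4 |
| midnight | 6.00 | 69.8 |
| midnight | 10.0 | 73.4 |
| midnight | 12.0 | 72.7 |
| midnight | 15.0 | 70.7 |
| midnight | 20.0 | 65.6 |
| winter | 5.00 | 64.6 |
| winter | 10.0 | 77.0 |
| winter | 15.0 | 81.3 |
| winter | 30.0 | 84.9 |
| winter | 60.0 | 82.6 |

(scatter of a reading: 0.3 percentage points)

- the flask with the highest amount of target, in percent of the starting material charged ("all alike" if they lie within 1.5 percentage points) (grey / red / violet / all alike)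
- final target, as a percentage of the starting material charged, in grey
- final target, as a percentage of the starting material charged, in red
- final target, as a percentage of the starting material charged, in violet



Start with the balance of the partner, the limiting reagent. It is charged at 0.950 equiv, so the recipe stands at 95.0%, the ceiling: the most target this partner charge can give, in percent of the starting material charged.

But the midnight and winter readings fall late on. Midnight, at 92 °C, drops from 72.7% to 65.6% between 12.0 min and 20.0 min. Winter, at 70 °C, slips from 84.9% to 82.6% between 30.0 min and 60.0 min. So something takes target away. Read as first-order tails, these give 9.15 × 10⁻⁴ min⁻¹ for winter and 0.0128 min⁻¹ for midnight, the faster of the two.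

Those runs differ in charge as well as temperature, so this is rough: over 2.0 h, those rates would bring the ceiling down to 85.1% at the winter rate and 20.4% at the midnight rate. My reckoning, then: run cold. Red, hotter than midnight, should land below that second figure, and violet should land between the two. Grey should come first, provided its making gets far enough in the time.

The forecast also picks grey: 77% (66% to 86%) there, 50% (38% to 62%) in violet and 2% (0% to 12%) in red, on the grounds that “Cooler runs therefore reach higher conversion”.

The flasks give 80.9% in grey, 46.1% in violet and 5.38% in red, so grey wins.

    starting material + partner + catalyst → catalyst + target (k = 283 M⁻² s⁻¹, Ea = 46.0 kJ mol⁻¹)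
    target ⇌ isomer of the product (K = 18.0, k = 9.40 × 10⁻⁴ s⁻¹, Ea = 117 kJ mol⁻¹, ΔH = −42.0 kJ mol⁻¹)
    (constants at 100 °C)

Conversion of starting material ends at 94.5% in red, higher than the 85.8% in grey, yet red holds less target. Red ends with 5.38% target and 89.1% isomer of the product; without that loss it would hold 94.5%, just under the ceiling of 95.0%, so this step is the main reason for red's low figure. In grey the same step is a part of the shortfall, 4.9 percentage points, and target plus isomer of the product reach 85.8%. The neighbour of grey at 65 mM, with partner down to 0.50% of its charge, gives 88.2% target and a sum of 94.5%.

All runs come from a simulation with made-up constants; scatter was added.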